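| flask | starting complex | incoming ligand | remark | time |
|---|---|---|---|---|
| grey | 0.35 M | 1.25 M | run made earlier |  |
| violet | 0.55 M | 1.25 M | run made earlier |  |
| teal | 0.25 M | 1.9 M | run made earlier |  |
| flask | 0.25 M | 1.25 M |  | 15 d |

- grey (time / d: complex with two exchanged / %, starting complex / %): 0.250: 4.4, 57.2; 0.417: 8.2, 39.1; 0.833: 13.3, 16.5; 1.67: 11.5, 3.9; 2.50: 6.2, 1.5; 5.00: 1.1, 1.7; 10.0: 0.3, 1.2
- violet (time / d: complex with two exchanged / %, starting complex / %): 0.250: 4.7, 57.3; 0.417: 7.5, 39.9; 0.833: 12.8, 16.7; 1.67: 11.7, 4.2; 2.50: 6.6, 1.9; 5.00: 1.2, 1.7; 10.0: 0.8, 2.0
- teal (time / d: complex with two exchanged / %, starting complex / %): 0.250: 7.9, 50.7; 0.625: 17.0, 19.0; 1.67: 7.8, 2.2; 4.00: 0.3, 0.7; 10.0: 0.3, 0.4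

(standard deviation of a reading: 0.3 percentage points)

- what was read earlier has a scatter of 0.3 percentage points, one standard deviation

- time up to 15 d at which complex with two exchanged stands highest
- the amount of complex with two exchanged, in percent of the starting complex charged, at that time
- the first time at which complex with two exchanged reaches 9.7%, in the same percent

Per day, the starting complex of the grey run falls at 2.13 /d between its first and third readings, from 0.250 d to 0.833 d, and that of the teal run at 2.62 /d between its first and second readings, from 0.250 d to 0.625 d, the two spans that carry most of the fall while the readings stand well above the scatter. Teal is faster by 1.23 times on 1.52 times the incoming ligand, so part of the loss does not follow the ligand. The grey and violet runs read alike within the scatter at different complex charges, so I take the flask's curve in percent to be theirs.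

I build the flask in stages. With the main step alone, pseudo-first-order in 5.00 equivalents of incoming ligand, the ceiling for complex with two exchanged is the whole charge. A straight line through the grey and teal rates splits the loss into 0.746 /M/d per molar of ligand plus 1.20 /d that needs none. Adding that ligand-free loss lowers the ceiling to the exchange share, the fraction of the starting complex's loss that runs through the ligand step: 43.7% in the flask. The rest of the chain lowers it again. Teal, with a share of 54.2%, read 17.0% at its highest, a peak per share of 31.4%. So I commit to 13.7% for the flask, and the grey run's highest reading, 13.3%, lies close to it.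

The forecast gives 13.9% at 1.1 d, and 9.7% first at 0.52 d, holding that the flask “should follow the grey and violet curves”. My height lies a little lower than its figure.

The flask gives 13.9% at 0.993 d and reaches 9.7% first at 0.485 d, so the forecast holds within its margins.

    starting complex + incoming ligand → leaving ligand + complex with one exchanged (k = 5.00 × 10⁻⁴ /M/min)
    complex with one exchanged + incoming ligand → leaving ligand + complex with two exchanged (k = 0.00150 /M/min)
    complex with two exchanged + incoming ligand → leaving ligand + complex with three exchanged (k = 6.80 × 10⁻⁴ /M/min)
    complex with three exchanged + incoming ligand → leaving ligand + complex with four exchanged (k = 1.80 × 10⁻⁴ /M/min)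
    starting complex ⇌ dormant form (K = 31.0, k = 9.70 × 10⁻⁴ /min)
    crystals ⇌ leaving ligand, rate k6*(cs6 - [leaving ligand]) while solid is left; crystals form when [leaving ligand] > cs6 (solubility = 0.110 M, k = 0.0240 /min)
    leaving ligand + complex with two exchanged → side product (k = 0.00200 /M/min)

At the start, the flask's starting complex goes to dormant form 1.6 times as fast as into the first exchange, forward step alone. At 0.993 d dormant form in the flask holds 54.2%, more than complex with two exchanged. The flask's peak per exchange share is 31.8%. The neighbour flask with 0.50 M of incoming ligand has a share of 23.7%, which at that peak per share gives 7.54%, and its highest amount stands at 7.81%.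

The numbers in the tables were generated by integration for substances that don't exist, and the scatter is random.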